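**Plan**
- Retrosynthesis: cut the three O–benzyl bonds first, then a helper C–S bond at Cγ of the side chain, then the Cα–Cβ bond of the nonanoyl chain (Cα is the CH2 next to the exocyclic C=O), then the C-2–acyl bond of the ring and the aryl–CH2 bond.
- Forward: the six-membered ring is not built but taken from all-cis cyclohexane-1,3,5-triol (mono-benzylation, oxidation to the 1,3-dione) and acylated at C-2 with a xanthyl-acetyl unit; the chain half is an aryl heptene from an iron-catalysed Grignard coupling.
- The halves are joined by radical addition of the acyl α-carbon to the terminal alkene carbon (xanthate group transfer); the sulfur helper is then removed reductively and one hydrogenolysis frees the catechol and the C-5 carbinol.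
- Enabling feature: the exocyclic ketone on C-2 of the enolised cyclohexane-1,3-dione ring stabilises a radical on its α-carbon, and the chain beyond Cβ is plain polymethylene, so an unactivated 1-alkene suffices as partner. Two donor carbons are thus united under neutral conditions, which spares the base-labile β-alkoxy triketone (E1cB aromatisation to a 2-acylresorcinol).
- Stereochemistry: C-5 is the one carbinol carbon of the triol that is not oxidised; it is stereogenic only through the position of the enol proton (see remark), so no stereocontrolling step is required.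

Key step: step 5

Remark: C-5 is stereogenic only while the enol proton rests on one ring oxygen; its shift to the other ring oxygen converts the drawn (5S) structure into its mirror image, so the target is a single, configurationally averaged substance, no enantioselective step is possible or needed, and every triketone below is written in the tautomer and with the descriptor of the target SMILES.

**Step 1**
Reactants: 1 cis,cis-cyclohexane-1,3,5-triol (all-cis, meso)
Product: 2 cis,cis-5-(benzyloxy)cyclohexane-1,3-diol (all-cis, meso)
Conditions: NaH (1.0 equiv), BnBr (1.0 equiv), DMF, 0 °C → rt; 1 in twofold excess, recovered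
Reagents that add atoms: benzyl bromide, BrCc1ccccc1
Why: Williamson etherification of the mono-alkoxide; with the threefold-symmetric triol in excess, statistical mono-benzylation should dominate, and since no ring C–O bond is touched the all-cis arrangement is retained.

**Step 2**
Reactants: 2 cis,cis-5-(benzyloxy)cyclohexane-1,3-diol
Product: 3 5-(benzyloxy)cyclohexane-1,3-dione
Conditions: Jones reagent (CrO3, H2SO4, H2O), acetone, 0 °C; i-PrOH quench
Reagents that add atoms: none
Why: Jones oxidation of both secondary carbinols should give the β-diketone (stable as its enol) while the benzyl ether is inert at 0 °C; the two carbinol stereocentres disappear and C-5 is non-stereogenic in the symmetric dione.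

**Step 3**
Reactants: 3 5-(benzyloxy)cyclohexane-1,3-dione; 4 2-[(ethoxycarbonothioyl)sulfanyl]acetic acid
Product: 6 (5S)-5-(benzyloxy)-2-{[(ethoxycarbonothioyl)sulfanyl]acetyl}-3-hydroxycyclohex-2-en-1-one (tautomer as drawn), via O-acyl enol ester 5 (not isolated)
Conditions: DCC (1.2 equiv), DMAP (1.2 equiv), CH2Cl2, 0 °C → rt; 1 M HCl wash
Reagents that add atoms: none
Why: Carbodiimide (Steglich-type) O-acylation of the enol followed by DMAP-mediated O→C acyl migration, the standard entry to 2-acylcyclohexane-1,3-diones; C-5 becomes formally stereogenic only through the enol position (see remark), so no selectivity question arises.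

**Step 4**
Reactants: 7 4-bromo-1,2-bis(benzyloxy)benzene; 8 7-bromohept-1-ene
Product: 10 1,2-bis(benzyloxy)-4-(hept-6-en-1-yl)benzene, via arylmagnesium bromide 9 (not isolated)
Conditions: Mg, THF, reflux; then FeCl3 (5 mol %), TMEDA (1.2 equiv), 8, THF, 0 °C → rt
Reagents that add atoms: none
Why: Grignard formation followed by iron-catalysed Kumada-type sp2–sp3 cross-coupling of the aryl Grignard reagent with a primary alkyl bromide, which should tolerate the terminal alkene and the benzyl ethers; no stereocentre is involved.

**Step 5**
Reactants: 6 (5S)-5-(benzyloxy)-2-{[(ethoxycarbonothioyl)sulfanyl]acetyl}-3-hydroxycyclohex-2-en-1-one; 10 1,2-bis(benzyloxy)-4-(hept-6-en-1-yl)benzene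
Product: 11 (5S)-5-(benzyloxy)-2-{9-[3,4-bis(benzyloxy)phenyl]-4-[(ethoxycarbonothioyl)sulfanyl]nonanoyl}-3-hydroxycyclohex-2-en-1-one (racemic at C-4 of the chain)
Conditions: dilauroyl peroxide (5 mol % portions until 6 is consumed), ClCH2CH2Cl (1 M), reflux, Ar; 10 (1.5 equiv)
Reagents that add atoms: none
Why: Undecyl radicals from the peroxide add to the C=S group of 6 and release the carbonyl-stabilised radical at the acyl α-carbon, which adds to the unsubstituted terminus of alkene 10; the secondary radical formed at Cγ takes the xanthate group from a further molecule of 6 and so carries the chain (degenerative xanthate group transfer, the closest known reaction type being the peroxide-initiated addition of S-(2-oxoalkyl) xanthates to unactivated 1-alkenes). The event joins two carbons that are both donors in polar chemistry, an enolisable α-carbon and an alkene carbon, which is possible because the α-acyl radical is electrophilic and the alkene electron-rich. No ring is closed. The only new stereocentre, the xanthate-bearing Cγ, should form without control as a racemate and is erased in step 6. The step needs site selectivity within the delocalised radical (side-chain carbon against ring C-2) and attack at the CH2 end of the alkene: C-2 is fully substituted and bonding there would forfeit the chelated enol, the alkene is monosubstituted, and chain transfer should outrun oligomerisation because the secondary adduct radical is less stabilised than the α-acyl radical. The medium is neutral, so the β-benzyloxy triketone is not exposed to E1cB loss of benzyl alcohol, which would lead to a 2-acylresorcinol.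

**Step 6**
Reactants: 11 (5S)-5-(benzyloxy)-2-{9-[3,4-bis(benzyloxy)phenyl]-4-[(ethoxycarbonothioyl)sulfanyl]nonanoyl}-3-hydroxycyclohex-2-en-1-one
Product: 12 (5S)-5-(benzyloxy)-2-{9-[3,4-bis(benzyloxy)phenyl]nonanoyl}-3-hydroxycyclohex-2-en-1-one
Conditions: (Me3Si)3SiH (1.5 equiv), AIBN (0.2 equiv), toluene, 85 °C
Reagents that add atoms: none
Why: Radical-chain reductive C–S cleavage of Barton–McCombie type, in which the silyl radical adds to the thiocarbonyl sulfur, β-scission releases the secondary Cγ radical and this abstracts hydrogen from the silane; the helper group and the uncontrolled stereocentre are removed together.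

**Step 7**
Reactants: 12 (5S)-5-(benzyloxy)-2-{9-[3,4-bis(benzyloxy)phenyl]nonanoyl}-3-hydroxycyclohex-2-en-1-one
Product: 13 (5S)-2-[9-(3,4-dihydroxyphenyl)nonanoyl]-3,5-dihydroxycyclohex-2-en-1-one (target)
Conditions: H2 (1 atm), Pd(OH)2/C, degassed EtOAc–EtOH, rt; filtration and evaporation
Reagents that add atoms: none
Why: Heterogeneous hydrogenolysis of the two aryl benzyl ethers and the secondary benzyl ether under neutral conditions should free catechol and carbinol at once with toluene as the only by-product, without dehydration of the β-hydroxy triketone or reduction of the chelated acyl group; C-5 is not touched.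

**Compound list**
1 | cis,cis-cyclohexane-1,3,5-triol | O[C@@H]1C[C@H](O)C[C@H](O)C1 | starting material
2 | cis,cis-5-(benzyloxy)cyclohexane-1,3-diol | O[C@@H]1C[C@H](O)C[C@H](OCc2ccccc2)C1 | intermediate
3 | 5-(benzyloxy)cyclohexane-1,3-dione | O=C1CC(=O)CC(OCc2ccccc2)C1 | intermediate
4 | 2-[(ethoxycarbonothioyl)sulfanyl]acetic acid | CCOC(=S)SCC(=O)O | starting material
5 | 5-(benzyloxy)-3-oxocyclohex-1-en-1-yl 2-[(ethoxycarbonothioyl)sulfanyl]acetate (racemic) | CCOC(=S)SCC(=O)OC1=CC(=O)CC(OCc2ccccc2)C1 | intermediate
6 | (5S)-5-(benzyloxy)-2-{[(ethoxycarbonothioyl)sulfanyl]acetyl}-3-hydroxycyclohex-2-en-1-one | CCOC(=S)SCC(=O)C1=C(O)C[C@H](OCc2ccccc2)CC1=O | intermediate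
7 | 4-bromo-1,2-bis(benzyloxy)benzene | Brc1ccc(OCc2ccccc2)c(OCc2ccccc2)c1 | starting material
8 | 7-bromohept-1-ene | C=CCCCCCBr | starting material
9 | [3,4-bis(benzyloxy)phenyl]magnesium bromide | Br[Mg]c1ccc(OCc2ccccc2)c(OCc2ccccc2)c1 | intermediate
10 | 1,2-bis(benzyloxy)-4-(hept-6-en-1-yl)benzene | C=CCCCCCc1ccc(OCc2ccccc2)c(OCc2ccccc2)c1 | intermediate
11 | (5S)-5-(benzyloxy)-2-{9-[3,4-bis(benzyloxy)phenyl]-4-[(ethoxycarbonothioyl)sulfanyl]nonanoyl}-3-hydroxycyclohex-2-en-1-one (racemic at chain C-4) | CCOC(=S)SC(CCCCCc1ccc(OCc2ccccc2)c(OCc2ccccc2)c1)CCC(=O)C1=C(O)C[C@H](OCc2ccccc2)CC1=O | intermediate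
12 | (5S)-5-(benzyloxy)-2-{9-[3,4-bis(benzyloxy)phenyl]nonanoyl}-3-hydroxycyclohex-2-en-1-one | O=C(CCCCCCCCc1ccc(OCc2ccccc2)c(OCc2ccccc2)c1)C1=C(O)C[C@H](OCc2ccccc2)CC1=O | intermediate
13 | (5S)-2-[9-(3,4-dihydroxyphenyl)nonanoyl]-3,5-dihydroxycyclohex-2-en-1-one | O=C(CCCCCCCCc1ccc(O)c(O)c1)C1=C(O)C[C@H](O)CC1=O | target

Total step count: 7
Longest linear sequence: 6 steps (1 → 2 → 3 → 6 → 11 → 12 → 13)

**Steps most likely to fail**

1. Step 5. The delocalised radical may bond through ring C-2 instead of the side-chain carbon, or chain propagation may stall because the radical is too stabilised, leaving both partners unconsumed. The fallback makes the same bond by enolate alkylation; it sets out from 3 and from 7 (through 9) and comes back at 12. Dione 3 would be O-acetylated (Ac2O, Et3N, CH2Cl2) to 5-(benzyloxy)-3-oxocyclohex-1-en-1-yl acetate F1 and isomerised (DMAP, MeCN) to (5S)-2-acetyl-5-(benzyloxy)-3-hydroxycyclohex-2-en-1-one F2. Grignard reagent 9 would be coupled under the conditions of step 4 with 1-bromo-7-chloroheptane to 1,2-bis(benzyloxy)-4-(7-chloroheptyl)benzene F3, and Finkelstein exchange (NaI, acetone) would give 1,2-bis(benzyloxy)-4-(7-iodoheptyl)benzene F4. Double deprotonation of F2 (LDA, 2.2 equiv, THF–DMPU, −78 °C) and alkylation of the terminal carbanion of the tricarbonyl dianion with F4 should give 12 directly; the temperature is kept low to avoid ring deprotonation and loss of benzyl alcohol.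

2. Step 3. The O→C acyl migration may stall at the enol ester, or the activated xanthyl-acetyl unit may be degraded (ketene formation, attack of DMAP at the thiocarbonyl group). The fallback forms the C–S bond last; it sets out from 3 and comes back at 6. Dione 3 would be O-acylated with chloroacetyl chloride (pyridine, CH2Cl2) to 5-(benzyloxy)-3-oxocyclohex-1-en-1-yl chloroacetate F5, the ester isomerised (catalytic DMAP, or AlCl3) to (5S)-5-(benzyloxy)-2-(chloroacetyl)-3-hydroxycyclohex-2-en-1-one F6, and the chloride displaced with potassium O-ethyl xanthate (acetone, 0 °C) to give 6.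

3. Step 7. Sulfur traces from step 6 may poison the catalyst so that the secondary benzyl ether survives, and forcing the hydrogenation may reduce the chelated acyl carbonyl. The fallback is a non-reductive Lewis-acid debenzylation that sets out from 12 and comes back at 13: BCl3 with pentamethylbenzene as cation scavenger (CH2Cl2, −78 °C), then aqueous work-up to hydrolyse the boron chelate of the triketone. No new compound is involved (F0).

**Further compounds**
F1 | step 5 | 5-(benzyloxy)-3-oxocyclohex-1-en-1-yl acetate | CC(=O)OC1=CC(=O)CC(OCc2ccccc2)C1
F2 | step 5 | (5S)-2-acetyl-5-(benzyloxy)-3-hydroxycyclohex-2-en-1-one | CC(=O)C1=C(O)C[C@H](OCc2ccccc2)CC1=O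
F3 | step 5 | 1,2-bis(benzyloxy)-4-(7-chloroheptyl)benzene | ClCCCCCCCc1ccc(OCc2ccccc2)c(OCc2ccccc2)c1
F4 | step 5 | 1,2-bis(benzyloxy)-4-(7-iodoheptyl)benzene | ICCCCCCCc1ccc(OCc2ccccc2)c(OCc2ccccc2)c1
F5 | step 3 | 5-(benzyloxy)-3-oxocyclohex-1-en-1-yl chloroacetate | O=C(CCl)OC1=CC(=O)CC(OCc2ccccc2)C1
F6 | step 3 | (5S)-5-(benzyloxy)-2-(chloroacetyl)-3-hydroxycyclohex-2-en-1-one | O=C(CCl)C1=C(O)C[C@H](OCc2ccccc2)CC1=O
F0 | step 7 | none | none
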